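**Retrosynthetic overview**
- Ring A (OH next to the chain, OMe next to CH3) and ring B (OMe next to the chain, OH next to CH3) differ only in which oxygen is methylated. The two free OH groups are traced back to a tert-butyl ether (ring A) and a THP ether (ring B), both removed in the last step.
- Both quinone rings are disconnected at once. Each comes from thermal ring expansion of a 4-hydroxy-4-(1-alkoxyallenyl)cyclobutenone: the cyclobutenone supplies C=O, C–OR, C–chain and C=O, the allene supplies C–OR and C–CH3.
- The unsymmetrical bis-cyclobutenone comes from a C14 di-Grignard reagent and two different squarate/lithioalkoxyallene adducts (di-tert-butyl squarate + methoxyallene for ring A; dimethyl squarate + THP-oxyallene for ring B), joined by 1,2-addition and carbonyl transposition.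
- Ring order: the four-membered rings are bought as squarate esters; rings A and B are formed together in one thermolysis; nothing is cyclised afterwards.

Assumption: the target has no stereocentre and no stereogenic double bond, so it is one achiral compound and no configuration has to be set; the linker is read as (CH2)14; stereocentres that arise on the way (THP acetal carbon, C4 of the cyclobutenones) are left uncontrolled and are all gone in the target.

**Route**

Step 1
Reactants: 1 2-(prop-2-yn-1-yloxy)oxane (racemic THP ether of propargyl alcohol)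
Product: 2 2-(propa-1,2-dien-1-yloxy)oxane (racemic)
Conditions: KOtBu (0.3 equiv), THF, 25 °C; distil
Reagents that add atoms: none
Why: Base-catalysed propargyl-to-allenyl ether isomerisation (the way methoxyallene itself is made) gives the conjugated alkoxyallene; no stereocentre is set.

Step 2
Reactants: 2 2-(propa-1,2-dien-1-yloxy)oxane; 3 dimethyl squarate (3,4-dimethoxycyclobut-3-ene-1,2-dione)
Product: 5 2,3-dimethoxy-4-[1-(oxan-2-yloxy)propa-1,2-dien-1-yl]-4-[(trimethylsilyl)oxy]cyclobut-2-en-1-one (racemic diastereomer mixture), via 1-lithio-1-(oxan-2-yloxy)propa-1,2-diene 4 (not isolated)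
Conditions: n-BuLi, THF, −78 °C; then 3, −78 °C; then Me3SiCl, −78 to 0 °C
Reagents that add atoms: chlorotrimethylsilane, C[Si](C)(C)Cl
Why: α-Lithiation of the alkoxyallene and 1,2-addition of the organolithium to one of the two equivalent squarate carbonyls (first stage of the Moore squarate sequence), with the tertiary alkoxide capped as its silyl ether so that later ionisation can only occur at the second carbinol; the new quaternary carbon is racemic and is destroyed in step 5.

Step 3
Reactants: 6 methoxyallene (1-methoxypropa-1,2-diene); 7 di-tert-butyl squarate (3,4-di-tert-butoxycyclobut-3-ene-1,2-dione)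
Product: 9 2,3-di-tert-butoxy-4-(1-methoxypropa-1,2-dien-1-yl)-4-[(trimethylsilyl)oxy]cyclobut-2-en-1-one (racemic), via 1-lithio-1-methoxypropa-1,2-diene 8 (not isolated)
Conditions: n-BuLi, THF, −78 °C; then 7, −78 °C; then Me3SiCl, −78 to 0 °C
Reagents that add atoms: chlorotrimethylsilane, C[Si](C)(C)Cl
Why: Same α-lithiation, organolithium 1,2-addition to a squarate ester and O-silylation as in step 2; the quaternary carbon is racemic and is destroyed in step 5.

Step 4
Reactants: 10 1,14-dibromotetradecane; 5 (1.0 equiv); 9 (1.0 equiv)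
Product: 13 2-tert-butoxy-4-hydroxy-3-{14-[4-hydroxy-2-methoxy-4-[1-(oxan-2-yloxy)propa-1,2-dien-1-yl]-3-oxocyclobut-1-en-1-yl]tetradecyl}-4-(1-methoxypropa-1,2-dien-1-yl)cyclobut-2-en-1-one (diastereomer mixture), via 1,14-bis(bromomagnesio)tetradecane 11 (not isolated), via bis(trimethylsilyl) ether 12 (not isolated)
Conditions: Mg, THF, 50 °C; add to 5 + 9 (1:1), THF, −78 to −30 °C; (CF3CO)2O, 2,6-lutidine, −78 to 0 °C; aq. NaHCO3; then Bu4NF, AcOH, THF, 0 °C; chromatography on Et3N-washed silica
Reagents that add atoms: water, O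
Why: Each C–Mg end adds 1,2 to the only carbonyl of 5 or 9, and trifluoroacetylation of the new alkoxides triggers the allylic ionisation/1,3-carbonyl transposition of the sequential-addition Moore squarate chemistry (loss of isobutene on the 9-derived side, of methanol after aqueous quench on the 5-derived side) before fluoride frees the tertiary alcohols; the mixed product is the statistical major component (about 2:1:1 against the two symmetric bis-adducts, which carry two tert-butyl or two THP groups and separate on silica), and no stereocentre needs control.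

Step 5
Reactants: 13 the unsymmetrical bis(4-hydroxycyclobutenone)
Product: 15 2-tert-butoxy-5-methoxy-6-methyl-3-{14-[2-methoxy-4-methyl-5-(oxan-2-yloxy)-3,6-dioxocyclohexa-1,4-dien-1-yl]tetradecyl}cyclohexa-2,5-diene-1,4-dione (racemic at the THP carbon only), via bis(o-quinone methide) 14 (not isolated)
Conditions: toluene (0.01 M, degassed), 110 °C, 2 h
Reagents that add atoms: none
Why: Proposed new method: each 4-hydroxy-4-(1-alkoxyallenyl)cyclobutenone should undergo conrotatory 4π ring opening with the hydroxyl rotating outwards, 6π-electrocyclisation onto the proximal allene C=C to give the 4-hydroxy o-quinone methide 14, and a formal 1,5-H shift from O–H to the exocyclic CH2 to give the methyl-quinone, so both fully substituted quinone rings form in one heating operation with the OR/chain and OR/CH3 pairs placed by construction; the closest known reaction type is the Moore thermal ring expansion of 4-alkenyl- and 4-allenyl-4-hydroxycyclobutenones to hydroquinones and o-quinone methides; no ring stereocentre remains.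

Step 6
Reactants: 15 the tert-butyl/THP-protected bis-quinone
Product: 16 2-hydroxy-5-methoxy-6-methyl-3-[14-(5-hydroxy-2-methoxy-4-methyl-3,6-dioxocyclohexa-1,4-dien-1-yl)tetradecyl]cyclohexa-2,5-diene-1,4-dione (target, achiral)
Conditions: CF3CO2H, CH2Cl2, H2O (5 equiv), 0 to 25 °C
Reagents that add atoms: none
Why: Acidolysis: the vinylogous tert-butyl ester loses isobutene (E1) and the vinylogous THP ester is hydrolysed as an acetal, while the two vinylogous methyl esters are stable to CF3CO2H at room temperature, so the OMe/OH pattern fixed in steps 2 to 4 is delivered unchanged.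

**Compound list**
1 | 2-(prop-2-yn-1-yloxy)oxane (racemic) | C#CCOC1CCCCO1 | starting material
2 | 2-(propa-1,2-dien-1-yloxy)oxane (racemic) | C=C=COC1CCCCO1 | intermediate
3 | dimethyl squarate (3,4-dimethoxycyclobut-3-ene-1,2-dione) | COC1=C(OC)C(=O)C1=O | starting material
4 | 1-lithio-1-(oxan-2-yloxy)propa-1,2-diene | [Li]C(OC1CCCCO1)=C=C | intermediate
5 | 2,3-dimethoxy-4-[1-(oxan-2-yloxy)propa-1,2-dien-1-yl]-4-[(trimethylsilyl)oxy]cyclobut-2-en-1-one (stereocentres uncontrolled) | COC1=C(OC)C(O[Si](C)(C)C)(C(OC2CCCCO2)=C=C)C1=O | intermediate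
6 | methoxyallene (1-methoxypropa-1,2-diene) | COC=C=C | starting material
7 | di-tert-butyl squarate (3,4-di-tert-butoxycyclobut-3-ene-1,2-dione) | CC(C)(C)OC1=C(OC(C)(C)C)C(=O)C1=O | starting material
8 | 1-lithio-1-methoxypropa-1,2-diene | [Li]C(OC)=C=C | intermediate
9 | 2,3-di-tert-butoxy-4-(1-methoxypropa-1,2-dien-1-yl)-4-[(trimethylsilyl)oxy]cyclobut-2-en-1-one (racemic) | CC(C)(C)OC1=C(OC(C)(C)C)C(O[Si](C)(C)C)(C(OC)=C=C)C1=O | intermediate
10 | 1,14-dibromotetradecane | BrCCCCCCCCCCCCCCBr | starting material
11 | 1,14-bis(bromomagnesio)tetradecane | Br[Mg]CCCCCCCCCCCCCC[Mg]Br | intermediate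
12 | 2-tert-butoxy-4-(1-methoxypropa-1,2-dien-1-yl)-3-{14-[2-methoxy-4-[1-(oxan-2-yloxy)propa-1,2-dien-1-yl]-3-oxo-4-[(trimethylsilyl)oxy]cyclobut-1-en-1-yl]tetradecyl}-4-[(trimethylsilyl)oxy]cyclobut-2-en-1-one (stereocentres uncontrolled) | C=C=C(OC)C1(O[Si](C)(C)C)C(CCCCCCCCCCCCCCC2=C(OC)C(=O)C2(O[Si](C)(C)C)C(OC3CCCCO3)=C=C)=C(OC(C)(C)C)C1=O | intermediate
13 | 2-tert-butoxy-4-hydroxy-3-{14-[4-hydroxy-2-methoxy-4-[1-(oxan-2-yloxy)propa-1,2-dien-1-yl]-3-oxocyclobut-1-en-1-yl]tetradecyl}-4-(1-methoxypropa-1,2-dien-1-yl)cyclobut-2-en-1-one (stereocentres uncontrolled) | C=C=C(OC)C1(O)C(CCCCCCCCCCCCCCC2=C(OC)C(=O)C2(O)C(OC3CCCCO3)=C=C)=C(OC(C)(C)C)C1=O | intermediate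
14 | 2-tert-butoxy-4-hydroxy-5-methoxy-6-methylidene-3-{14-[6-hydroxy-2-methoxy-4-methylidene-5-(oxan-2-yloxy)-3-oxocyclohexa-1,5-dien-1-yl]tetradecyl}cyclohexa-2,4-dien-1-one (bis-o-quinone methide, racemic at the THP carbon) | C=C1C(OC)=C(O)C(CCCCCCCCCCCCCCC2=C(OC)C(=O)C(=C)C(OC3CCCCO3)=C2O)=C(OC(C)(C)C)C1=O | intermediate
15 | 2-tert-butoxy-5-methoxy-6-methyl-3-{14-[2-methoxy-4-methyl-5-(oxan-2-yloxy)-3,6-dioxocyclohexa-1,4-dien-1-yl]tetradecyl}cyclohexa-2,5-diene-1,4-dione (racemic at the THP carbon) | CC1=C(OC)C(=O)C(CCCCCCCCCCCCCCC2=C(OC)C(=O)C(C)=C(OC3CCCCO3)C2=O)=C(OC(C)(C)C)C1=O | intermediate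
16 | 2-hydroxy-5-methoxy-6-methyl-3-[14-(5-hydroxy-2-methoxy-4-methyl-3,6-dioxocyclohexa-1,4-dien-1-yl)tetradecyl]cyclohexa-2,5-diene-1,4-dione (achiral) | COC1=C(C)C(=O)C(O)=C(CCCCCCCCCCCCCCC2=C(OC)C(=O)C(C)=C(O)C2=O)C1=O | target

**Step count and risk**
Total step count: 6. Longest linear sequence: 5 steps (steps 1, 2, 4, 5, 6; step 3 is a one-step branch).

Three steps most likely to fail:

Step 4. It is statistical (at most about half of the material can become the mixed product). It also needs clean 1,2-addition of a Grignard end to a hindered vinylogous-ester carbonyl, no O-to-O silyl migration before the anhydride quench, and survival of two acid-sensitive alkoxyallenes. The fallback gives up the mixed coupling and desymmetrises only at the end. It sets out from 3, 8 and 11. Organolithium 8 is added to 3 and the alkoxide silylated to give 2,3-dimethoxy-4-(1-methoxypropa-1,2-dien-1-yl)-4-[(trimethylsilyl)oxy]cyclobut-2-en-1-one F1. Reagent 11 and two equivalents of F1, then (CF3CO)2O, give the symmetric bis(trimethylsilyl) ether F2. Bu4NF/AcOH gives the symmetric bis(4-hydroxycyclobutenone) F3. Heating in toluene gives, through the symmetric bis(o-quinone methide) F4, the tetramethoxy bis-quinone F5, with no statistical loss up to this point. NaOH (2 equiv, aqueous THF, 0 °C) then cleaves one vinylogous methyl ester per ring, because the hydroxyquinone anion formed resists a second hydrolysis. Either position is attacked, so 16 is only the statistically favoured isomer (2:1:1 with the two symmetric isomers). It is isolated by preparative reversed-phase HPLC, which is the weak point of this fallback; the symmetric isomers are re-methylated to F5 and recycled. The fallback comes back to the route at 16.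

Step 5. The allene variant of the ring expansion is not established, two expansions must succeed in one molecule, and the o-quinone methide could dimerise or be trapped by a free OH before it tautomerises. The fallback separates ring formation from aromatisation. It sets out from 12, isolated by leaving out the fluoride treatment in step 4. Heating 12 in toluene gives the bis(4-silyloxy o-quinone methide) F6, which carries no free OH and cannot undergo the H shift. Bu4NF/AcOH at 0 °C then removes both silyl groups and the resulting phenoxides are protonated at the exocyclic CH2. This gives 15, where the fallback comes back to the route.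

Step 2. α-Lithiation of the THP-bearing allene and its addition to the squarate have no direct precedent, and the acetal may interfere. The fallback changes the masking group to the well-behaved methoxymethyl ether. It sets out from 3 and comes back to the route at 16. 3-(Methoxymethoxy)prop-1-yne F7 is isomerised with KOtBu to 1-(methoxymethoxy)propa-1,2-diene F8 and lithiated with n-BuLi to 1-lithio-1-(methoxymethoxy)propa-1,2-diene F9. Addition to 3 and silylation give 2,3-dimethoxy-4-[1-(methoxymethoxy)propa-1,2-dien-1-yl]-4-[(trimethylsilyl)oxy]cyclobut-2-en-1-one F10. With F10 in place of 5, the operations of steps 4 and 5 (with 9 and 11) give in turn the bis(trimethylsilyl) ether F11, the bis(4-hydroxycyclobutenone) F12, the bis(o-quinone methide) F13 and the bis-quinone F14. CF3CO2H/H2O removes the tert-butyl and methoxymethyl groups together to give 16.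

Further compounds
F1 | step 4 | 2,3-dimethoxy-4-(1-methoxypropa-1,2-dien-1-yl)-4-[(trimethylsilyl)oxy]cyclobut-2-en-1-one | COC1=C(OC)C(O[Si](C)(C)C)(C(OC)=C=C)C1=O
F2 | step 4 | 1,14-bis{2-methoxy-4-(1-methoxypropa-1,2-dien-1-yl)-3-oxo-4-[(trimethylsilyl)oxy]cyclobut-1-en-1-yl}tetradecane | C=C=C(OC)C1(O[Si](C)(C)C)C(CCCCCCCCCCCCCCC2=C(OC)C(=O)C2(O[Si](C)(C)C)C(OC)=C=C)=C(OC)C1=O
F3 | step 4 | 1,14-bis[4-hydroxy-2-methoxy-4-(1-methoxypropa-1,2-dien-1-yl)-3-oxocyclobut-1-en-1-yl]tetradecane | C=C=C(OC)C1(O)C(CCCCCCCCCCCCCCC2=C(OC)C(=O)C2(O)C(OC)=C=C)=C(OC)C1=O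
F4 | step 4 | 1,14-bis(6-hydroxy-2,5-dimethoxy-4-methylidene-3-oxocyclohexa-1,5-dien-1-yl)tetradecane | C=C1C(OC)=C(O)C(CCCCCCCCCCCCCCC2=C(OC)C(=O)C(=C)C(OC)=C2O)=C(OC)C1=O
F5 | step 4 | 1,14-bis(2,5-dimethoxy-4-methyl-3,6-dioxocyclohexa-1,4-dien-1-yl)tetradecane | CC1=C(OC)C(=O)C(CCCCCCCCCCCCCCC2=C(OC)C(=O)C(C)=C(OC)C2=O)=C(OC)C1=O
F6 | step 5 | 2-tert-butoxy-5-methoxy-6-methylidene-3-{14-[2-methoxy-4-methylidene-5-(oxan-2-yloxy)-3-oxo-6-[(trimethylsilyl)oxy]cyclohexa-1,5-dien-1-yl]tetradecyl}-4-[(trimethylsilyl)oxy]cyclohexa-2,4-dien-1-one | C=C1C(OC)=C(O[Si](C)(C)C)C(CCCCCCCCCCCCCCC2=C(OC)C(=O)C(=C)C(OC3CCCCO3)=C2O[Si](C)(C)C)=C(OC(C)(C)C)C1=O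
F7 | step 2 | 3-(methoxymethoxy)prop-1-yne | COCOCC#C
F8 | step 2 | 1-(methoxymethoxy)propa-1,2-diene | COCOC=C=C
F9 | step 2 | 1-lithio-1-(methoxymethoxy)propa-1,2-diene | [Li]C(OCOC)=C=C
F10 | step 2 | 2,3-dimethoxy-4-[1-(methoxymethoxy)propa-1,2-dien-1-yl]-4-[(trimethylsilyl)oxy]cyclobut-2-en-1-one | COCOC(=C=C)C1(O[Si](C)(C)C)C(OC)=C(OC)C1=O
F11 | step 2 | analogue of 12 with methoxymethoxy in place of oxan-2-yloxy | C=C=C(OC)C1(O[Si](C)(C)C)C(CCCCCCCCCCCCCCC2=C(OC)C(=O)C2(O[Si](C)(C)C)C(OCOC)=C=C)=C(OC(C)(C)C)C1=O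
F12 | step 2 | analogue of 13 with methoxymethoxy in place of oxan-2-yloxy | C=C=C(OC)C1(O)C(CCCCCCCCCCCCCCC2=C(OC)C(=O)C2(O)C(OCOC)=C=C)=C(OC(C)(C)C)C1=O
F13 | step 2 | analogue of 14 with methoxymethoxy in place of oxan-2-yloxy | C=C1C(OC)=C(O)C(CCCCCCCCCCCCCCC2=C(OC)C(=O)C(=C)C(OCOC)=C2O)=C(OC(C)(C)C)C1=O
F14 | step 2 | analogue of 15 with methoxymethoxy in place of oxan-2-yloxy | CC1=C(OC)C(=O)C(CCCCCCCCCCCCCCC2=C(OC)C(=O)C(C)=C(OCOC)C2=O)=C(OC(C)(C)C)C1=O
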